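## The problem

The target 42 is built on a 5,6-epoxy-4-hydroxycyclohex-2-en-1-one; the ring is numbered C1 (ketone), C2 (nitrogen-bearing), C3, C4 (carbinol), C5–C6 (oxirane) throughout. C2 carries the nitrogen of a (2E,4R)-2,4-dimethyloct-2-enamide. C4 carries an all-E hepta-2,4,6-trienamide whose nitrogen sits on a 2-amino-3-hydroxycyclopent-2-enone. Three contiguous ring stereocentres (4S,5R,6S) are needed, with the tertiary hydroxyl on the face of the oxirane. C5 and C6 can be tied to each other by an intramolecular displacement, but the fully substituted C4 needs its own control element, and the methyl-bearing carbon of the acyl chain is out of reach of the ring and must be made separately. The skeleton is modest; the difficulty is the density of oxygen on a ring that is one dehydration away from an arene. The epoxy ketone, the doubly allylic tertiary alcohol, the enamide, the triene and the acidic cyclopentenone enol tolerate neither strong acid or base nor hydride or oxidant, so both chains must arrive late and under near-neutral conditions. The handle for the ring is that C4, C5, C6 and C1 are four contiguous oxygen-bearing carbons: they coincide with C2, C3, C4 and C5 of a D-glucopyranoside branched at C2, and C2 and C3 of the target are C6 and C1 of that sugar. Joining sugar C6 to sugar C1 therefore converts a pyranoside into the carbocycle with oxygen pattern and absolute configuration already in place.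

## Retrosynthesis

**The triene.** The first cut is the single bond between the second and third carbon of the trienyl chain (counted from C4). It divides 42 into the E-alkenylstannane 33 and the bromodienamide 41. A Stille coupling forms this bond without base and with retention of both alkene geometries. The neighbouring options, olefination of a C4 aldehyde or acylation of the aminocyclopentenone as the last step, would expose an epoxy quinol to ylides or acylating agents. 33 is the hydrostannylation product of the terminal alkyne 32, which is released from the bis-silylated 31. The forward sequence must place tin on the terminal alkyne carbon, syn to hydrogen.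

**The C2–N bond.** Cutting the enamide C–N bond of 31 gives the 2-iodoenone 21 and the primary amide 30; 21 comes from enone 20 by α-iodination. Target C2 is sugar C6, which must be a methylene during ring formation, so nitrogen cannot be carried through the carbohydrate stage. The enone α-carbon is the one position that can be functionalised after the ring is complete. The cut also lets the remote stereocentre travel in 30. The coupling must tolerate an oxirane next to a ketone and needs the alkyne and the hydroxyl masked.

**The oxirane.** Opening the C5–O bond of 20 leads to 18, in which C5 carries a mesylate trans to a C6 benzoate; 18 derives from enone 16 through alcohol 17. Displacement at C5 by the C6 oxygen, with inversion, lets both oxirane carbons take their configuration from stereocentres already present. A nucleophilic epoxidation of a dienone would give that up. The forward reaction must free the C6 alkoxide and close the ring faster than the ketone enolises. The C4 oxygen must be silylated, because it is also trans to the C5 leaving group.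

**The enone.** The C2=C3 double bond of 16 is traced back to the β-hydroxy ketone 14. Dehydration is the normal fate of such aldols and removes the one stereocentre that ring formation does not control.

**The ring.** The C2–C3 bond of 14 is an aldol bond. Cutting it, reading the ketone as a hydrated enol ether and the carbinol as a masked aldehyde, gives the methyl hex-5-enopyranoside 12, in which sugar C6 and C1 are ring C2 and C3. No other ring bond can be cut to leave a cyclic precursor that already holds all three oxygenated stereocentres; a cut between two oxygenated carbons would demand a stereoselective C–C bond formation instead. The forward reaction must hydrate only the enol ether and close a six-membered ring onto an aldehyde with a fully substituted neighbour.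

**From 12 to the sugar.** 12 is reached from the tertiary alcohol 7 through 8–11, which differentiate the oxygens:
- O4 becomes the benzoate (future oxirane oxygen).
- O3 is the p-methoxybenzyl ether (future leaving group).
- O2 becomes a silyl ether.
- C6 becomes the iodide for elimination.

The C4–alkyne bond is then cut in 7, giving the 2-ulose 4 and the silylacetylene 5, added as its lithium salt 6. The axial anomeric methoxyl is the element that directs the nucleophile to the β face and so sets C4. 4 goes back through 3 and 2 to methyl α-D-glucopyranoside 1. The alkyne is preferred over a ready-made alkenyl group because it survives every later reagent and is unmasked only at the end.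

**The acyl chain.** Amide 30 is cut at its C2=C3 double bond into the α-branched alcohol 26 (oxidised in situ) and the stabilised ylide 27. 26 comes from the imides 25 and 24, assembled from the oxazolidinone 22 and hexanoyl chloride 23. An auxiliary-controlled methylation sets the isolated (R) centre reliably, and a stabilised Wittig reagent gives the E trisubstituted alkene.

**The bromodienamide.** 41 is cut at its amide bond into the acid 36 and the aminocyclopentenone salt 39. 36 comes from the enolate 34 via the aldehyde 35; 39 comes from cyclopentane-1,3-dione 37 via the oxime 38. Both halves are achiral and short.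

## Roads not taken

Alternative 1: The cut is the C4–C5 ring bond. A seven-membered vicinal dione, para-tropoquinone A2, would contract under NaOMe in methanol by a benzilic ester shift to the para-quinol ester A1.
- Merits: one operation gives the six-membered dienone with the C4 carbinol and the first chain carbon (as ester); no protecting groups are needed.
- Weak points: A2 is not a catalogue compound and is electrophilic at three carbonyls and two enone termini, so methoxide has several competing sites. A1 is achiral, so C5, C6 and the absolute configuration are still open and a desymmetrising epoxidation is needed anyway. Turning the ester into the trienyl chain requires hydride chemistry on a cross-conjugated dienone that aromatises easily. The C2 nitrogen is no closer.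
- Comparison: it reaches a ring far sooner than the chosen plan, but that ring has no stereochemistry. It needs the key step of Alternative 3 as well and is therefore dominated by it. The chosen plan is longer but arrives at 20 with every ring stereocentre fixed.

Alternative 2: The cut is four C–O bonds at once. The C1-silyloxy C4-alkynyl cyclohexadiene A4 would add singlet oxygen across C3 and C6, anti to the silyloxy group, and Co(TPP) would isomerise the endoperoxide in the same flask to the syn bis-epoxide A3.
- Merits: both oxirane oxygens come from one molecule of dioxygen, so the syn relation between the C4 oxygen and the C5–C6 oxirane is guaranteed by mechanism. Oxidation at C1 and β-elimination would then open the C3–C4 oxirane to the quinol A5 (described under Alternative 3) in very few steps.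
- Weak points: the absolute configuration rests on an enantiopure A4 and on facial selectivity from a single allylic silyloxy group. A4 is a 1,3-diene with an allylic leaving group, one elimination away from an aryl alkyne. Ene reaction and the rearrangement of the endoperoxide to a hydroxy enone compete.
- Comparison: in step count and in the way it sets relative configuration this road is better than the chosen one. The chosen plan sets against it an absolute configuration taken from the chiral pool and stable, well-behaved intermediates up to the enone stage.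

Alternative 3: The cut is the two C–O bonds of the oxirane. The achiral quinol A6, as its sodium alkoxide (NaN(SiMe3)2), would be epoxidised by trityl hydroperoxide in the presence of a dialkyl tartrate on one enone arm, syn to the C4 oxygen, giving A5.
- Merits: this is the shortest route. A5 is 20 without its triethylsilyl group, so steps 1–14 would be replaced by three or four operations, and the alkoxide direction secures the syn relation.
- Weak points: enantioselectivity must come wholly from the tartrate-modified reagent acting on two enantiotopic enone arms of a 4-alkynyl quinol. Over-epoxidation to the bis-epoxide and dienone–phenol-type rearrangement of A6 are the expected losses, and any shortfall in enantiopurity would be carried to the end.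
- Comparison: if the desymmetrisation is highly selective, this road is clearly superior in step economy. The chosen plan sets against it only certainty: C5 and C6 come from the glucoside 1, C4 from a substrate-controlled addition, and diastereomers, not enantiomers, would have to be removed.

Key step: step 10

Remark: potassium glutaconaldehyde enolate 34 is taken as a catalogue compound (otherwise one step from pyridine–SO3 and KOH); carbocycles are numbered as in the target, and PMB = 4-methoxybenzyl, TES = triethylsilyl, TIPS = triisopropylsilyl.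

## Steps

Step 1
Reactants: 1 methyl α-D-glucopyranoside
Product: 2 methyl 4,6-O-[(R)-benzylidene]-α-D-glucopyranoside
Conditions: PhCH(OMe)2, CSA (cat.), DMF, 60 °C, reduced pressure
Reagents that add atoms: benzaldehyde dimethyl acetal, COC(OC)c1ccccc1
Why: Thermodynamic transacetalisation closes the trans-fused 1,3-dioxane on O4 and O6 with equatorial phenyl and leaves the 2,3-diol free; 2 is also commercially available.

Step 2
Reactants: 2 methyl 4,6-O-[(R)-benzylidene]-α-D-glucopyranoside
Product: 3 methyl 4,6-O-[(R)-benzylidene]-3-O-(4-methoxybenzyl)-α-D-glucopyranoside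
Conditions: NaH (2.2 equiv), THF, rt; CuCl2 (1.1 equiv); PMBCl, n-Bu4NI (cat.), reflux
Reagents that add atoms: 4-methoxybenzyl chloride, COc1ccc(CCl)cc1
Why: Williamson etherification under chelate control: alkylation of the divalent copper chelate of the 2,3-dialkoxide of this diol is known to favour O3 with benzyl and allyl halides, against the O2 preference of the free diol.

Step 3
Reactants: 3 methyl 4,6-O-[(R)-benzylidene]-3-O-(4-methoxybenzyl)-α-D-glucopyranoside
Product: 4 methyl 4,6-O-[(R)-benzylidene]-3-O-(4-methoxybenzyl)-α-D-arabino-hexopyranosid-2-ulose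
Conditions: Dess–Martin periodinane, NaHCO3, CH2Cl2, rt
Reagents that add atoms: none
Why: Dess–Martin oxidation of the only free hydroxyl; the buffered neutral medium avoids β-elimination of O4 across the new ketone and spares the acetal and the PMB ether.

Step 4
Reactants: 4 methyl 4,6-O-[(R)-benzylidene]-3-O-(4-methoxybenzyl)-α-D-arabino-hexopyranosid-2-ulose; 5 (triisopropylsilyl)acetylene
Product: 7 methyl 4,6-O-[(R)-benzylidene]-3-O-(4-methoxybenzyl)-2-C-[(triisopropylsilyl)ethynyl]-α-D-glucopyranoside, via lithium (triisopropylsilyl)acetylide 6 (not isolated)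
Conditions: 5, n-BuLi, THF, −78 °C; then 4, −78 to −40 °C; aq. NH4Cl
Reagents that add atoms: none
Why: 1,2-Addition of a lithium acetylide to a pyranosid-2-ulose. The axial anomeric methoxyl blocks the α face and the nucleophile enters axially from the β face, anti to the C1–OMe bond, so the alkynyl group ends axial and the tertiary hydroxyl equatorial (gluco), which is C4 of the target. The weakly basic acetylide at low temperature limits enolisation toward C3.

Step 5
Reactants: 7 methyl 4,6-O-[(R)-benzylidene]-3-O-(4-methoxybenzyl)-2-C-[(triisopropylsilyl)ethynyl]-α-D-glucopyranoside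
Product: 8 methyl 3-O-(4-methoxybenzyl)-2-C-[(triisopropylsilyl)ethynyl]-α-D-glucopyranoside
Conditions: CSA (cat.), MeOH, rt
Reagents that add atoms: none
Why: Acid-catalysed transacetalisation to methanol removes the benzylidene group; PMB ether, methyl glycoside, silylalkyne and tertiary propargylic alcohol tolerate catalytic CSA at room temperature.

Step 6
Reactants: 8 methyl 3-O-(4-methoxybenzyl)-2-C-[(triisopropylsilyl)ethynyl]-α-D-glucopyranoside
Product: 9 methyl 6-deoxy-6-iodo-3-O-(4-methoxybenzyl)-2-C-[(triisopropylsilyl)ethynyl]-α-D-glucopyranoside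
Conditions: I2, PPh3, imidazole, THF, rt
Reagents that add atoms: iodine, II
Why: Garegg–Samuelsson iodination; the alkoxyphosphonium pathway is selective for the primary hydroxyl over the secondary and tertiary ones.

Step 7
Reactants: 9 methyl 6-deoxy-6-iodo-3-O-(4-methoxybenzyl)-2-C-[(triisopropylsilyl)ethynyl]-α-D-glucopyranoside
Product: 10 methyl 4-O-benzoyl-6-deoxy-6-iodo-3-O-(4-methoxybenzyl)-2-C-[(triisopropylsilyl)ethynyl]-α-D-glucopyranoside
Conditions: BzCl, pyridine, DMAP (cat.), CH2Cl2, 0 °C
Reagents that add atoms: benzoyl chloride, O=C(Cl)c1ccccc1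
Why: Acylation of the only secondary hydroxyl; the tertiary propargylic alcohol does not react under these conditions. The benzoate later releases the oxirane oxygen under the conditions of ring closure.

Step 8
Reactants: 10 methyl 4-O-benzoyl-6-deoxy-6-iodo-3-O-(4-methoxybenzyl)-2-C-[(triisopropylsilyl)ethynyl]-α-D-glucopyranoside
Product: 11 methyl 4-O-benzoyl-6-deoxy-6-iodo-3-O-(4-methoxybenzyl)-2-O-triethylsilyl-2-C-[(triisopropylsilyl)ethynyl]-α-D-glucopyranoside
Conditions: TESOTf, 2,6-lutidine, CH2Cl2, −40 to 0 °C
Reagents that add atoms: triethylsilyl trifluoromethanesulfonate, CC[Si](CC)(CC)OS(=O)(=O)C(F)(F)F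
Why: Silyl triflate silylation of a hindered tertiary alcohol. The ether keeps the C4 oxygen from closing the wrong oxirane in step 14 and is removed together with the alkyne silyl group in step 22.

Step 9
Reactants: 11 methyl 4-O-benzoyl-6-deoxy-6-iodo-3-O-(4-methoxybenzyl)-2-O-triethylsilyl-2-C-[(triisopropylsilyl)ethynyl]-α-D-glucopyranoside
Product: 12 methyl 4-O-benzoyl-6-deoxy-3-O-(4-methoxybenzyl)-2-O-triethylsilyl-2-C-[(triisopropylsilyl)ethynyl]-α-D-xylo-hex-5-enopyranoside (gluco-configured at the branch)
Conditions: DBU, THF, reflux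
Reagents that add atoms: none
Why: E2 dehydroiodination of a 6-iodopyranoside with an amidine base, the standard access to hex-5-enopyranosides; a fluoride-free base is chosen so that the silyl groups and the benzoate stay in place.

Step 10
Reactants: 12 methyl 4-O-benzoyl-6-deoxy-3-O-(4-methoxybenzyl)-2-O-triethylsilyl-2-C-[(triisopropylsilyl)ethynyl]-α-D-xylo-hex-5-enopyranoside
Product: 14 (3S,4S,5S,6S)-6-(benzoyloxy)-3-hydroxy-5-[(4-methoxybenzyl)oxy]-4-[(triethylsilyl)oxy]-4-[(triisopropylsilyl)ethynyl]cyclohexan-1-one, via open-chain trifluoroacetoxymercurio keto aldehyde 13 (not isolated)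
Conditions: Hg(OCOCF3)2 (10 mol %), acetone–H2O (4:1), rt
Reagents that add atoms: water, O
Why: Divalent mercury adds to the terminal carbon (sugar C6) of the exocyclic enol ether and water to sugar C5; the hemiketal opens to the ketone, the anomeric hemiacetal loses methanol, and the α-mercurio ketone 13 adds to the freed aldehyde. This is the Ferrier carbocyclisation of 6-deoxyhex-5-enopyranosides with a catalytic mercury salt. The ring closes by a 6-(enolendo)-exo-trig aldol that forms the C2–C3 bond of the target. The one new stereocentre, the C3 carbinol, is expected axial and trans to the C5 ether from a chair transition state in which mercury bridges the two oxygens, but its configuration does not matter because step 11 removes it. C4, C5 and C6 are carried over unchanged from the sugar. The step needs regioselectivity, which the polarity of the enol ether fixes, and chemoselectivity over the alkyne and the anisyl ring, which the far higher nucleophilicity of the enol ether and the triisopropylsilyl shield should secure. The near-neutral medium should leave silyl ether, PMB ether and benzoate untouched.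

Step 11
Reactants: 14 (3S,4S,5S,6S)-6-(benzoyloxy)-3-hydroxy-5-[(4-methoxybenzyl)oxy]-4-[(triethylsilyl)oxy]-4-[(triisopropylsilyl)ethynyl]cyclohexan-1-one
Product: 16 (4R,5S,6S)-6-(benzoyloxy)-5-[(4-methoxybenzyl)oxy]-4-[(triethylsilyl)oxy]-4-[(triisopropylsilyl)ethynyl]cyclohex-2-en-1-one, via 3-O-methanesulfonate 15 (not isolated)
Conditions: MsCl, Et3N, CH2Cl2, 0 °C to rt
Reagents that add atoms: none
Why: Mesylation of the β-hydroxy ketone and E1cB elimination in the same flask, the usual conversion of these aldols into cyclohexenones. The C6 centre is trans to its neighbour and has no drive to epimerise; the change of the C4 descriptor is a priority effect only.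

Step 12
Reactants: 16 (4R,5S,6S)-6-(benzoyloxy)-5-[(4-methoxybenzyl)oxy]-4-[(triethylsilyl)oxy]-4-[(triisopropylsilyl)ethynyl]cyclohex-2-en-1-one
Product: 17 (4R,5S,6S)-6-(benzoyloxy)-5-hydroxy-4-[(triethylsilyl)oxy]-4-[(triisopropylsilyl)ethynyl]cyclohex-2-en-1-one
Conditions: DDQ, CH2Cl2–pH 7 buffer, 0 °C to rt
Reagents that add atoms: none
Why: Oxidative cleavage of the PMB ether through its benzylic oxocarbenium ion, hydrolysed by water; enone, benzoate, silyl ether and silylalkyne are inert to DDQ.

Step 13
Reactants: 17 (4R,5S,6S)-6-(benzoyloxy)-5-hydroxy-4-[(triethylsilyl)oxy]-4-[(triisopropylsilyl)ethynyl]cyclohex-2-en-1-one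
Product: 18 (4R,5S,6S)-6-(benzoyloxy)-5-[(methylsulfonyl)oxy]-4-[(triethylsilyl)oxy]-4-[(triisopropylsilyl)ethynyl]cyclohex-2-en-1-one
Conditions: MsCl, pyridine, DMAP (cat.), CH2Cl2, 0 °C
Reagents that add atoms: methanesulfonyl chloride, CS(=O)(=O)Cl
Why: Sulfonylation turns the C5 oxygen, trans to the C6 benzoate, into a leaving group; pyridine is too weak a base to enolise the ketone or to drive benzoate migration.

Step 14
Reactants: 18 (4R,5S,6S)-6-(benzoyloxy)-5-[(methylsulfonyl)oxy]-4-[(triethylsilyl)oxy]-4-[(triisopropylsilyl)ethynyl]cyclohex-2-en-1-one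
Product: 20 (4R,5R,6S)-5,6-epoxy-4-[(triethylsilyl)oxy]-4-[(triisopropylsilyl)ethynyl]cyclohex-2-en-1-one, via 6-hydroxy 5-mesylate 19 (not isolated)
Conditions: K2CO3, MeOH, 0 °C
Reagents that add atoms: none
Why: Methanolysis of the activated α-keto benzoate frees the C6 alkoxide, which displaces the trans C5 mesylate by intramolecular SN2 (3-exo-tet) from the diaxial half-chair. Inversion at C5 puts the oxirane on the face of the C4 oxygen (5R,6S); the silylated C4 oxygen cannot compete, and the tertiary TES ether and TIPS-alkyne are stable to carbonate in methanol.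

Step 15
Reactants: 20 (4R,5R,6S)-5,6-epoxy-4-[(triethylsilyl)oxy]-4-[(triisopropylsilyl)ethynyl]cyclohex-2-en-1-one
Product: 21 (4R,5R,6S)-5,6-epoxy-2-iodo-4-[(triethylsilyl)oxy]-4-[(triisopropylsilyl)ethynyl]cyclohex-2-en-1-one
Conditions: I2, pyridine–CH2Cl2 (1:1), rt, dark
Reagents that add atoms: iodine, II
Why: Johnson α-iodination of an enone (pyridine addition, iodination, elimination), known for 4,4-disubstituted cyclohexenones; the silylated alkyne and the non-enolisable epoxy ketone should not react.

Step 16
Reactants: 22 (R)-4-benzyl-1,3-oxazolidin-2-one; 23 hexanoyl chloride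
Product: 24 (R)-4-benzyl-3-hexanoyl-1,3-oxazolidin-2-one
Conditions: n-BuLi, THF, −78 °C; then 23, −78 to 0 °C
Reagents that add atoms: none
Why: N-Acylation of the lithiated Evans oxazolidinone with an acid chloride.

Step 17
Reactants: 24 (R)-4-benzyl-3-hexanoyl-1,3-oxazolidin-2-one
Product: 25 (R)-4-benzyl-3-[(R)-2-methylhexanoyl]-1,3-oxazolidin-2-one
Conditions: NaN(SiMe3)2, THF, −78 °C; MeI
Reagents that add atoms: iodomethane, CI
Why: Evans alkylation: the chelated Z sodium enolate is methylated on the face opposite the benzyl group, which with the (R)-auxiliary gives the (R)-2-methylhexanoyl unit.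

Step 18
Reactants: 25 (R)-4-benzyl-3-[(R)-2-methylhexanoyl]-1,3-oxazolidin-2-one
Product: 26 (R)-2-methylhexan-1-ol
Conditions: LiBH4, MeOH (1 equiv), Et2O, 0 °C
Reagents that add atoms: none
Why: Reductive cleavage of the imide gives the primary alcohol without touching the α-stereocentre and returns the auxiliary.

Step 19
Reactants: 26 (R)-2-methylhexan-1-ol; 27 ethyl 2-(triphenylphosphoranylidene)propanoate
Product: 29 ethyl (2E,4R)-2,4-dimethyloct-2-enoate, via (R)-2-methylhexanal 28 (not isolated)
Conditions: Dess–Martin periodinane, NaHCO3, CH2Cl2, 0 °C to rt; then 27, rt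
Reagents that add atoms: none
Why: Oxidation and Wittig olefination in one flask spare the configurationally labile α-branched aldehyde from isolation; the stabilised α-methyl ylide should give the E trisubstituted alkene.

Step 20
Reactants: 29 ethyl (2E,4R)-2,4-dimethyloct-2-enoate
Product: 30 (2E,4R)-2,4-dimethyloct-2-enamide
Conditions: Me3Al, NH4Cl, toluene, 0 to 50 °C; aq. HCl
Reagents that add atoms: ammonium chloride, [NH4+].[Cl-]
Why: Weinreb amidation: the aluminium amide formed from Me3Al and NH4Cl converts the ester directly into the primary amide; the α-methyl, β-branched enoate resists conjugate addition.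

Step 21
Reactants: 21 (4R,5R,6S)-5,6-epoxy-2-iodo-4-[(triethylsilyl)oxy]-4-[(triisopropylsilyl)ethynyl]cyclohex-2-en-1-one; 30 (2E,4R)-2,4-dimethyloct-2-enamide
Product: 31 (2E,4R)-2,4-dimethyl-N-{(4R,5R,6S)-5,6-epoxy-1-oxo-4-[(triethylsilyl)oxy]-4-[(triisopropylsilyl)ethynyl]cyclohex-2-en-2-yl}oct-2-enamide
Conditions: CuI (20 mol %), MeNHCH2CH2NHMe (40 mol %), Cs2CO3, THF, 50 °C
Reagents that add atoms: none
Why: Goldberg-type amidation of an alkenyl iodide with a primary amide under monovalent copper and a diamine ligand, a coupling known for α-iodoenones. The ring has no enolisable hydrogen, and the silyl groups mask the hydroxyl and the alkyne C–H, which would otherwise bind copper.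

Step 22
Reactants: 31 (2E,4R)-2,4-dimethyl-N-{(4R,5R,6S)-5,6-epoxy-1-oxo-4-[(triethylsilyl)oxy]-4-[(triisopropylsilyl)ethynyl]cyclohex-2-en-2-yl}oct-2-enamide
Product: 32 (2E,4R)-N-[(4R,5R,6S)-5,6-epoxy-4-ethynyl-4-hydroxy-1-oxocyclohex-2-en-2-yl]-2,4-dimethyloct-2-enamide
Conditions: n-Bu4NF, AcOH, THF, 0 °C
Reagents that add atoms: none
Why: Fluoride cleaves the tertiary silyl ether and the alkynyl C–Si bond in one operation; acetic acid buffering keeps the medium near neutral for the epoxy ketone and the enamide.

Step 23
Reactants: 32 (2E,4R)-N-[(4R,5R,6S)-5,6-epoxy-4-ethynyl-4-hydroxy-1-oxocyclohex-2-en-2-yl]-2,4-dimethyloct-2-enamide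
Product: 33 (2E,4R)-N-{(4R,5R,6S)-5,6-epoxy-4-hydroxy-1-oxo-4-[(E)-2-(tributylstannyl)ethenyl]cyclohex-2-en-2-yl}-2,4-dimethyloct-2-enamide
Conditions: n-Bu3SnH, PdCl2(PPh3)2 (3 mol %), THF, 0 °C
Reagents that add atoms: tributyltin hydride, CCCC[SnH](CCCC)CCCC
Why: Palladium-catalysed syn hydrostannylation of a terminal alkyne (the precatalyst is reduced to zerovalent palladium by the stannane). The fully substituted propargylic carbon directs tin to the terminal carbon and gives the E-alkenylstannane; the terminal alkyne should react well before the hindered enone.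

Step 24
Reactants: 34 potassium (1E,3E)-5-oxopenta-1,3-dien-1-olate
Product: 35 (2E,4E)-5-bromopenta-2,4-dienal
Conditions: PPh3, Br2, CH2Cl2, 0 °C to rt
Reagents that add atoms: bromine, BrBr
Why: Deoxybromination of a vinylogous carboxylate by Ph3PBr2 formed in the flask; the all-trans bromodienal is the thermodynamic isomer.

Step 25
Reactants: 35 (2E,4E)-5-bromopenta-2,4-dienal
Product: 36 (2E,4E)-5-bromopenta-2,4-dienoic acid
Conditions: NaClO2, NaH2PO4, 2-methylbut-2-ene, t-BuOH–H2O, rt
Reagents that add atoms: sodium chlorite, [Na+].[O-]Cl=O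
Why: Pinnick oxidation of an enal; the alkene scavenger removes hypochlorous acid, so the bromodiene is not chlorinated.

Step 26
Reactants: 37 cyclopentane-1,3-dione
Product: 38 2-(hydroxyimino)cyclopentane-1,3-dione
Conditions: NaNO2, aq. HCl, 0 °C
Reagents that add atoms: sodium nitrite, [Na+].[O-]N=O
Why: C-Nitrosation of the enolised 1,3-dione at C2 and tautomerisation to the oxime, the classical entry to 2-amino-1,3-dicarbonyl compounds.

Step 27
Reactants: 38 2-(hydroxyimino)cyclopentane-1,3-dione
Product: 39 2-amino-3-hydroxycyclopent-2-en-1-one hydrochloride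
Conditions: H2 (1 atm), Pd/C, HCl, MeOH, rt
Reagents that add atoms: hydrogen chloride, Cl
Why: Hydrogenolysis of the oxime N–O bond and reduction of the C=N bond; the amine is trapped as its hydrochloride, which prevents self-condensation.

Step 28
Reactants: 36 (2E,4E)-5-bromopenta-2,4-dienoic acid; 39 2-amino-3-hydroxycyclopent-2-en-1-one hydrochloride
Product: 41 (2E,4E)-5-bromo-N-(2-hydroxy-5-oxocyclopent-1-en-1-yl)penta-2,4-dienamide, via (2E,4E)-5-bromopenta-2,4-dienoyl chloride 40 (not isolated)
Conditions: (COCl)2, DMF (cat.), CH2Cl2, 0 °C to rt; then 39, pyridine, THF, 0 °C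
Reagents that add atoms: none
Why: Acid chloride formation and N-acylation; the amine is more nucleophilic than the enol oxygen, and a brief aqueous LiOH treatment would cleave any enol ester.

Step 29
Reactants: 33 (2E,4R)-N-{(4R,5R,6S)-5,6-epoxy-4-hydroxy-1-oxo-4-[(E)-2-(tributylstannyl)ethenyl]cyclohex-2-en-2-yl}-2,4-dimethyloct-2-enamide; 41 (2E,4E)-5-bromo-N-(2-hydroxy-5-oxocyclopent-1-en-1-yl)penta-2,4-dienamide
Product: 42 (2E,4R)-N-{(1S,5S,6R)-5-hydroxy-5-[(1E,3E,5E)-7-[(2-hydroxy-5-oxocyclopent-1-en-1-yl)amino]-7-oxohepta-1,3,5-trien-1-yl]-2-oxo-7-oxabicyclo[4.1.0]hept-3-en-3-yl}-2,4-dimethyloct-2-enamide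
Conditions: PdCl2(MeCN)2 (10 mol %), DMF, rt, dark
Reagents that add atoms: none
Why: Stille coupling of an alkenylstannane with an alkenyl bromide on zerovalent palladium formed in situ; it proceeds with retention at both alkene termini and needs no base, so the epoxy quinol, the enamide and the acidic enol should survive.

## Compound list

1 | methyl α-D-glucopyranoside | CO[C@H]1O[C@H](CO)[C@@H](O)[C@H](O)[C@H]1O | starting material
2 | methyl 4,6-O-[(R)-benzylidene]-α-D-glucopyranoside | CO[C@H]1O[C@@H]2CO[C@@H](c3ccccc3)O[C@H]2[C@H](O)[C@H]1O | intermediate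
3 | methyl 4,6-O-[(R)-benzylidene]-3-O-(4-methoxybenzyl)-α-D-glucopyranoside | CO[C@H]1O[C@@H]2CO[C@@H](c3ccccc3)O[C@H]2[C@H](OCc4ccc(OC)cc4)[C@H]1O | intermediate
4 | methyl 4,6-O-[(R)-benzylidene]-3-O-(4-methoxybenzyl)-α-D-arabino-hexopyranosid-2-ulose | CO[C@H]1O[C@@H]2CO[C@@H](c3ccccc3)O[C@H]2[C@H](OCc4ccc(OC)cc4)C1=O | intermediate
5 | (triisopropylsilyl)acetylene | C#C[Si](C(C)C)(C(C)C)C(C)C | starting material
6 | lithium (triisopropylsilyl)acetylide | [Li]C#C[Si](C(C)C)(C(C)C)C(C)C | intermediate (not isolated)
7 | methyl 4,6-O-[(R)-benzylidene]-3-O-(4-methoxybenzyl)-2-C-[(triisopropylsilyl)ethynyl]-α-D-glucopyranoside | CO[C@H]1O[C@@H]2CO[C@@H](c3ccccc3)O[C@H]2[C@H](OCc4ccc(OC)cc4)[C@]1(O)C#C[Si](C(C)C)(C(C)C)C(C)C | intermediate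
8 | methyl 3-O-(4-methoxybenzyl)-2-C-[(triisopropylsilyl)ethynyl]-α-D-glucopyranoside | CO[C@H]1O[C@H](CO)[C@@H](O)[C@H](OCc2ccc(OC)cc2)[C@]1(O)C#C[Si](C(C)C)(C(C)C)C(C)C | intermediate
9 | methyl 6-deoxy-6-iodo-3-O-(4-methoxybenzyl)-2-C-[(triisopropylsilyl)ethynyl]-α-D-glucopyranoside | CO[C@H]1O[C@H](CI)[C@@H](O)[C@H](OCc2ccc(OC)cc2)[C@]1(O)C#C[Si](C(C)C)(C(C)C)C(C)C | intermediate
10 | methyl 4-O-benzoyl-6-deoxy-6-iodo-3-O-(4-methoxybenzyl)-2-C-[(triisopropylsilyl)ethynyl]-α-D-glucopyranoside | CO[C@H]1O[C@H](CI)[C@@H](OC(=O)c2ccccc2)[C@H](OCc2ccc(OC)cc2)[C@]1(O)C#C[Si](C(C)C)(C(C)C)C(C)C | intermediate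
11 | methyl 4-O-benzoyl-6-deoxy-6-iodo-3-O-(4-methoxybenzyl)-2-O-triethylsilyl-2-C-[(triisopropylsilyl)ethynyl]-α-D-glucopyranoside | CO[C@H]1O[C@H](CI)[C@@H](OC(=O)c2ccccc2)[C@H](OCc2ccc(OC)cc2)[C@]1(O[Si](CC)(CC)CC)C#C[Si](C(C)C)(C(C)C)C(C)C | intermediate
12 | methyl 4-O-benzoyl-6-deoxy-3-O-(4-methoxybenzyl)-2-O-triethylsilyl-2-C-[(triisopropylsilyl)ethynyl]-α-D-xylo-hex-5-enopyranoside | CO[C@H]1OC(=C)[C@@H](OC(=O)c2ccccc2)[C@H](OCc2ccc(OC)cc2)[C@]1(O[Si](CC)(CC)CC)C#C[Si](C(C)C)(C(C)C)C(C)C | intermediate
13 | 4-O-benzoyl-6-deoxy-3-O-(4-methoxybenzyl)-2-O-triethylsilyl-6-(trifluoroacetoxymercurio)-2-C-[(triisopropylsilyl)ethynyl]-D-xylo-hexos-5-ulose (open chain) | O=C[C@@](O[Si](CC)(CC)CC)(C#C[Si](C(C)C)(C(C)C)C(C)C)[C@@H](OCc1ccc(OC)cc1)[C@H](OC(=O)c1ccccc1)C(=O)C[Hg]OC(=O)C(F)(F)F | intermediate (not isolated)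
14 | (3S,4S,5S,6S)-6-(benzoyloxy)-3-hydroxy-5-[(4-methoxybenzyl)oxy]-4-[(triethylsilyl)oxy]-4-[(triisopropylsilyl)ethynyl]cyclohexan-1-one | O[C@H]1CC(=O)[C@@H](OC(=O)c2ccccc2)[C@H](OCc2ccc(OC)cc2)[C@]1(O[Si](CC)(CC)CC)C#C[Si](C(C)C)(C(C)C)C(C)C | intermediate
15 | 3-O-methanesulfonate of 14 | CS(=O)(=O)O[C@H]1CC(=O)[C@@H](OC(=O)c2ccccc2)[C@H](OCc2ccc(OC)cc2)[C@]1(O[Si](CC)(CC)CC)C#C[Si](C(C)C)(C(C)C)C(C)C | intermediate (not isolated)
16 | (4R,5S,6S)-6-(benzoyloxy)-5-[(4-methoxybenzyl)oxy]-4-[(triethylsilyl)oxy]-4-[(triisopropylsilyl)ethynyl]cyclohex-2-en-1-one | C1=C[C@@](O[Si](CC)(CC)CC)(C#C[Si](C(C)C)(C(C)C)C(C)C)[C@@H](OCc2ccc(OC)cc2)[C@H](OC(=O)c2ccccc2)C1=O | intermediate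
17 | (4R,5S,6S)-6-(benzoyloxy)-5-hydroxy-4-[(triethylsilyl)oxy]-4-[(triisopropylsilyl)ethynyl]cyclohex-2-en-1-one | C1=C[C@@](O[Si](CC)(CC)CC)(C#C[Si](C(C)C)(C(C)C)C(C)C)[C@@H](O)[C@H](OC(=O)c2ccccc2)C1=O | intermediate
18 | (4R,5S,6S)-6-(benzoyloxy)-5-[(methylsulfonyl)oxy]-4-[(triethylsilyl)oxy]-4-[(triisopropylsilyl)ethynyl]cyclohex-2-en-1-one | C1=C[C@@](O[Si](CC)(CC)CC)(C#C[Si](C(C)C)(C(C)C)C(C)C)[C@@H](OS(C)(=O)=O)[C@H](OC(=O)c2ccccc2)C1=O | intermediate
19 | (4R,5S,6S)-6-hydroxy-5-[(methylsulfonyl)oxy]-4-[(triethylsilyl)oxy]-4-[(triisopropylsilyl)ethynyl]cyclohex-2-en-1-one | C1=C[C@@](O[Si](CC)(CC)CC)(C#C[Si](C(C)C)(C(C)C)C(C)C)[C@@H](OS(C)(=O)=O)[C@H](O)C1=O | intermediate (not isolated)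
20 | (4R,5R,6S)-5,6-epoxy-4-[(triethylsilyl)oxy]-4-[(triisopropylsilyl)ethynyl]cyclohex-2-en-1-one | C1=C[C@@](O[Si](CC)(CC)CC)(C#C[Si](C(C)C)(C(C)C)C(C)C)[C@@H]2O[C@@H]2C1=O | intermediate
21 | (4R,5R,6S)-5,6-epoxy-2-iodo-4-[(triethylsilyl)oxy]-4-[(triisopropylsilyl)ethynyl]cyclohex-2-en-1-one | IC1=C[C@@](O[Si](CC)(CC)CC)(C#C[Si](C(C)C)(C(C)C)C(C)C)[C@@H]2O[C@@H]2C1=O | intermediate
22 | (R)-4-benzyl-1,3-oxazolidin-2-one | O=C1N[C@H](Cc2ccccc2)CO1 | starting material
23 | hexanoyl chloride | CCCCCC(Cl)=O | starting material
24 | (R)-4-benzyl-3-hexanoyl-1,3-oxazolidin-2-one | CCCCCC(=O)N1[C@H](Cc2ccccc2)COC1=O | intermediate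
25 | (R)-4-benzyl-3-[(R)-2-methylhexanoyl]-1,3-oxazolidin-2-one | CCCC[C@@H](C)C(=O)N1[C@H](Cc2ccccc2)COC1=O | intermediate
26 | (R)-2-methylhexan-1-ol | CCCC[C@@H](C)CO | intermediate
27 | ethyl 2-(triphenylphosphoranylidene)propanoate | CCOC(=O)C(C)=P(c1ccccc1)(c1ccccc1)c1ccccc1 | starting material
28 | (R)-2-methylhexanal | CCCC[C@@H](C)C=O | intermediate (not isolated)
29 | ethyl (2E,4R)-2,4-dimethyloct-2-enoate | CCCC[C@@H](C)/C=C(\C)C(=O)OCC | intermediate
30 | (2E,4R)-2,4-dimethyloct-2-enamide | CCCC[C@@H](C)/C=C(\C)C(N)=O | intermediate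
31 | (2E,4R)-2,4-dimethyl-N-{(4R,5R,6S)-5,6-epoxy-1-oxo-4-[(triethylsilyl)oxy]-4-[(triisopropylsilyl)ethynyl]cyclohex-2-en-2-yl}oct-2-enamide | CCCC[C@@H](C)/C=C(\C)C(=O)NC1=C[C@@](O[Si](CC)(CC)CC)(C#C[Si](C(C)C)(C(C)C)C(C)C)[C@@H]2O[C@@H]2C1=O | intermediate
32 | (2E,4R)-N-[(4R,5R,6S)-5,6-epoxy-4-ethynyl-4-hydroxy-1-oxocyclohex-2-en-2-yl]-2,4-dimethyloct-2-enamide | CCCC[C@@H](C)/C=C(\C)C(=O)NC1=C[C@@](O)(C#C)[C@@H]2O[C@@H]2C1=O | intermediate
33 | (2E,4R)-N-{(4R,5R,6S)-5,6-epoxy-4-hydroxy-1-oxo-4-[(E)-2-(tributylstannyl)ethenyl]cyclohex-2-en-2-yl}-2,4-dimethyloct-2-enamide | CCCC[C@@H](C)/C=C(\C)C(=O)NC1=C[C@@](O)(/C=C/[Sn](CCCC)(CCCC)CCCC)[C@@H]2O[C@@H]2C1=O | intermediate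
34 | potassium (1E,3E)-5-oxopenta-1,3-dien-1-olate (glutaconaldehyde potassium salt) | [K+].[O-]/C=C/C=C/C=O | starting material
35 | (2E,4E)-5-bromopenta-2,4-dienal | Br/C=C/C=C/C=O | intermediate
36 | (2E,4E)-5-bromopenta-2,4-dienoic acid | Br/C=C/C=C/C(O)=O | intermediate
37 | cyclopentane-1,3-dione | O=C1CCC(=O)C1 | starting material
38 | 2-(hydroxyimino)cyclopentane-1,3-dione | O=C1CCC(=O)C1=NO | intermediate
39 | 2-amino-3-hydroxycyclopent-2-en-1-one hydrochloride | Cl.NC1=C(O)CCC1=O | intermediate
40 | (2E,4E)-5-bromopenta-2,4-dienoyl chloride | Br/C=C/C=C/C(Cl)=O | intermediate (not isolated)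
41 | (2E,4E)-5-bromo-N-(2-hydroxy-5-oxocyclopent-1-en-1-yl)penta-2,4-dienamide | Br/C=C/C=C/C(=O)NC1=C(O)CCC1=O | intermediate
42 | (2E,4R)-N-{(1S,5S,6R)-5-hydroxy-5-[(1E,3E,5E)-7-[(2-hydroxy-5-oxocyclopent-1-en-1-yl)amino]-7-oxohepta-1,3,5-trien-1-yl]-2-oxo-7-oxabicyclo[4.1.0]hept-3-en-3-yl}-2,4-dimethyloct-2-enamide | CCCC[C@@H](C)/C=C(\C)C(=O)NC1=C[C@@](O)(/C=C/C=C/C=C/C(=O)NC2=C(O)CCC2=O)[C@@H]2O[C@@H]2C1=O | target

## Step count and least certain steps

Total step count: 29. Longest linear sequence: 19 steps (steps 1–15, 21, 22, 23 and 29). The acyl chain (steps 16–20) and the bromodienamide (steps 24–28) are made in parallel.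

**Step 10 (key step).** Three processes could divert the reaction:
- mercuration of the silylalkyne or the anisyl ring in place of the enol ether;
- protodemercuration of the open-chain mercurial before it cyclises, because the aldehyde has a fully substituted neighbour and the aldol may be slow;
- loss of the triethylsilyl ether to the trifluoroacetic acid set free from the catalyst.

The fallback sets out from 12 and avoids the metal. Mild acid hydration of the enol ether (PPTS, wet acetone) should give the open-chain 1,5-keto aldehyde 4-O-benzoyl-6-deoxy-3-O-(4-methoxybenzyl)-2-O-triethylsilyl-2-C-[(triisopropylsilyl)ethynyl]-D-xylo-hexos-5-ulose F1. An amine-mediated intramolecular aldol addition (pyrrolidine, AcOH, CH2Cl2) would then close the same C2–C3 bond, and the route is rejoined at 14.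

**Step 2.** Alkylation may go to O2 or to both oxygens, because the free diol of the α-glucoside prefers O2 and the copper chelate has to overturn that preference. The fallback sets out from 2. Selective 2-O-benzoylation (N-benzoylimidazole, CHCl3, reflux) gives methyl 2-O-benzoyl-4,6-O-[(R)-benzylidene]-α-D-glucopyranoside F2. Acid-catalysed etherification with 4-methoxybenzyl trichloroacetimidate (TfOH cat.) gives methyl 2-O-benzoyl-4,6-O-[(R)-benzylidene]-3-O-(4-methoxybenzyl)-α-D-glucopyranoside F3. Zemplén methanolysis (NaOMe, MeOH) returns to 3.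

**Step 14.** Enolisation of the α-benzoyloxy ketone could expel the β-mesylate (E1cB) before methanolysis frees the C6 oxygen, or the benzoate could migrate. The fallback removes the ketone during ring closure and sets out from 18. Luche reduction (NaBH4, CeCl3, MeOH, −78 °C) gives the allylic alcohol F4 (the C1 carbinol of 18, either epimer). K2CO3 in methanol then closes the oxirane to the epoxy allylic alcohol F5 (the C1 carbinol of 20). Oxidation with MnO2 returns to 20.

**Step 21.** The iodo epoxy enone could be destroyed before coupling, by opening of the oxirane by the diamine or the amide anion or by reductive loss of iodine; oxidative addition at the hindered iodide could also be slow. The fallback moves the amidation ahead of the oxirane and sets out from 16.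
- Iodination (I2, pyridine) gives the 2-iodo derivative of 16, F6.
- Amidation with 30 under the conditions of step 21 gives the 2-amido enone F7.
- DDQ gives the C5 alcohol F8.
- MsCl in pyridine gives the C5 mesylate F9.
- K2CO3 in methanol closes the oxirane and returns to 31.

**Step 23.** Tin could add to the internal alkyne carbon, or the palladium hydride could reduce the enone or open the epoxy ketone. The fallback replaces tin by silicon and sets out from 32. Platinum-catalysed hydrosilylation (PtCl2, XPhos, BnMe2SiH, THF), which is β-E-selective for propargylic alcohols, gives the (E)-2-(benzyldimethylsilyl)ethenyl carbinol F10. A fluoride-promoted Hiyama–Denmark coupling with 41 (n-Bu4NF, Pd2(dba)3, THF) then arrives directly at 42.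

## Further compounds

F1 | step 10 | 4-O-benzoyl-6-deoxy-3-O-(4-methoxybenzyl)-2-O-triethylsilyl-2-C-[(triisopropylsilyl)ethynyl]-D-xylo-hexos-5-ulose (open-chain keto aldehyde) | O=C[C@@](O[Si](CC)(CC)CC)(C#C[Si](C(C)C)(C(C)C)C(C)C)[C@@H](OCc1ccc(OC)cc1)[C@H](OC(=O)c1ccccc1)C(C)=O
F2 | step 2 | methyl 2-O-benzoyl-4,6-O-[(R)-benzylidene]-α-D-glucopyranoside | CO[C@H]1O[C@@H]2CO[C@@H](c3ccccc3)O[C@H]2[C@H](O)[C@H]1OC(=O)c1ccccc1
F3 | step 2 | methyl 2-O-benzoyl-4,6-O-[(R)-benzylidene]-3-O-(4-methoxybenzyl)-α-D-glucopyranoside | CO[C@H]1O[C@@H]2CO[C@@H](c3ccccc3)O[C@H]2[C@H](OCc4ccc(OC)cc4)[C@H]1OC(=O)c1ccccc1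
F4 | step 14 | C1 carbinol of 18 (C1 epimers; C4, C5, C6 as in 18) | C1=C[C@@](O[Si](CC)(CC)CC)(C#C[Si](C(C)C)(C(C)C)C(C)C)[C@@H](OS(C)(=O)=O)[C@H](OC(=O)c2ccccc2)C1O
F5 | step 14 | C1 carbinol of 20 (C1 epimers; C4, C5, C6 as in 20) | C1=C[C@@](O[Si](CC)(CC)CC)(C#C[Si](C(C)C)(C(C)C)C(C)C)[C@@H]2O[C@@H]2C1O
F6 | step 21 | (4R,5S,6S)-6-(benzoyloxy)-2-iodo-5-[(4-methoxybenzyl)oxy]-4-[(triethylsilyl)oxy]-4-[(triisopropylsilyl)ethynyl]cyclohex-2-en-1-one | IC1=C[C@@](O[Si](CC)(CC)CC)(C#C[Si](C(C)C)(C(C)C)C(C)C)[C@@H](OCc2ccc(OC)cc2)[C@H](OC(=O)c2ccccc2)C1=O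
F7 | step 21 | (2E,4R)-N-{(4R,5S,6S)-6-(benzoyloxy)-5-[(4-methoxybenzyl)oxy]-1-oxo-4-[(triethylsilyl)oxy]-4-[(triisopropylsilyl)ethynyl]cyclohex-2-en-2-yl}-2,4-dimethyloct-2-enamide | CCCC[C@@H](C)/C=C(\C)C(=O)NC1=C[C@@](O[Si](CC)(CC)CC)(C#C[Si](C(C)C)(C(C)C)C(C)C)[C@@H](OCc2ccc(OC)cc2)[C@H](OC(=O)c2ccccc2)C1=O
F8 | step 21 | C5 alcohol from F7 (p-methoxybenzyl group removed) | CCCC[C@@H](C)/C=C(\C)C(=O)NC1=C[C@@](O[Si](CC)(CC)CC)(C#C[Si](C(C)C)(C(C)C)C(C)C)[C@@H](O)[C@H](OC(=O)c2ccccc2)C1=O
F9 | step 21 | C5 methanesulfonate of F8 | CCCC[C@@H](C)/C=C(\C)C(=O)NC1=C[C@@](O[Si](CC)(CC)CC)(C#C[Si](C(C)C)(C(C)C)C(C)C)[C@@H](OS(C)(=O)=O)[C@H](OC(=O)c2ccccc2)C1=O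
F10 | step 23 | (2E,4R)-N-{(4R,5R,6S)-4-[(E)-2-(benzyldimethylsilyl)ethenyl]-5,6-epoxy-4-hydroxy-1-oxocyclohex-2-en-2-yl}-2,4-dimethyloct-2-enamide | CCCC[C@@H](C)/C=C(\C)C(=O)NC1=C[C@@](O)(/C=C/[Si](C)(C)Cc3ccccc3)[C@@H]2O[C@@H]2C1=O
A1 | alternative 1 | methyl 1-hydroxy-4-oxocyclohexa-2,5-diene-1-carboxylate | COC(=O)C1(O)C=CC(=O)C=C1
A2 | alternative 1 | cyclohepta-3,6-diene-1,2,5-trione (para-tropoquinone) | O=C1C=CC(=O)C(=O)C=C1
A3 | alternative 2 | syn 3,4:5,6-bis-epoxide of the C1 tert-butyldimethylsilyl ether, with the triisopropylsilylethynyl group on C4 and both oxiranes anti to the silyloxy group | C1[C@@H]3O[C@]3(C#C[Si](C(C)C)(C(C)C)C(C)C)[C@@H]2O[C@@H]2[C@H]1O[Si](C)(C)C(C)(C)C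
A4 | alternative 2 | (1S)-1-(tert-butyldimethylsilyloxy)-4-[(triisopropylsilyl)ethynyl]cyclohexa-3,5-diene | CC(C)(C)[Si](C)(C)O[C@H]1CC=C(C#C[Si](C(C)C)(C(C)C)C(C)C)C=C1
A5 | alternative 3 | (4R,5R,6S)-5,6-epoxy-4-hydroxy-4-[(triisopropylsilyl)ethynyl]cyclohex-2-en-1-one | C1=C[C@@](O)(C#C[Si](C(C)C)(C(C)C)C(C)C)[C@@H]2O[C@@H]2C1=O
A6 | alternative 3 | 4-hydroxy-4-[(triisopropylsilyl)ethynyl]cyclohexa-2,5-dien-1-one | O=C1C=CC(O)(C#C[Si](C(C)C)(C(C)C)C(C)C)C=C1
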